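**Retrosynthetic overview**

1. Oxolane numbering used throughout: O1, C2 (aryl), C3 (OH, CH2OH), C4 (arylmethyl), C5 (CH2); the target is 2R,3S,4S.
2. Enabling feature: C3 carries both OH and CH2OH, so C3, its oxygen and the exocyclic CH2OH carbon are a latent α-hydroxy acid. Closed into a 1,3-dioxolan-4-one (a temporary ring, spiro to the later oxolane at C3), C3 becomes an enolate carbon, and the ring methylene C5, 1,3 to C3 through C4, can carry a sulfonate.
3. Key disconnection, both bonds at once: C2–C3 (aldol) and O1–C5 (5-exo-tet etherification) between benzyl-protected vanillin, which brings O1=C2, and that enolate/sulfonate.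
4. Stereochemistry: C3 is bought with dimethyl (S)-malate; C4 is relayed from it by anti-selective Fráter–Seebach alkylation; C3 is carried through its enolate by the tert-butyl acetal centre; C2 is set in the key step.
5. Ring order: dioxolanone (step 4), oxolane (step 7); the dioxolanone is then opened by hydride to the C3–OH/CH2OH pair (step 8) and the phenols are freed (step 9).

Key step: step 7

**Route**

Step 1
Reactants: 1 4-(benzyloxy)-3-methoxybenzyl alcohol
Product: 2 4-(benzyloxy)-3-methoxybenzyl bromide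
Conditions: PBr3 (0.4 equiv), Et2O, 0 °C; used without storage
Reagents that add atoms: phosphorus tribromide, BrP(Br)Br
Why: Bromination of an activated benzylic alcohol through its phosphite ester (SN2-type) should be clean, and the aryl benzyl ether is inert to PBr3.

Step 2
Reactants: 3 dimethyl (S)-malate; 2 4-(benzyloxy)-3-methoxybenzyl bromide
Product: 5 dimethyl (2S,3R)-3-{[4-(benzyloxy)-3-methoxyphenyl]methyl}-2-hydroxybutanedioate, via dilithium alkoxide-enolate 4 (not isolated)
Conditions: LiN(SiMe3)2 (2.1 equiv), THF, −78 to −20 °C; then 2, −78 to 0 °C; AcOH quench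
Reagents that add atoms: none
Why: Fráter–Seebach alkylation: the chelated dilithium alkoxide-enolate should take up the benzylic bromide on the face anti to the C2 oxygen, giving the anti (2S,3R) product and so setting the future C4.

Step 3
Reactants: 5 dimethyl (2S,3R)-3-{[4-(benzyloxy)-3-methoxyphenyl]methyl}-2-hydroxybutanedioate
Product: 6 (2S,3R)-3-{[4-(benzyloxy)-3-methoxyphenyl]methyl}-2-hydroxybutanedioic acid
Conditions: LiOH·H2O (3 equiv), THF/H2O, 0 °C to rt; then 1 M HCl to pH 2
Reagents that add atoms: lithium hydroxide, [Li+].[OH-]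
Why: Saponification by acyl–oxygen cleavage should proceed without epimerization, since the carboxylates formed are poor C–H acids.

Step 4
Reactants: 6 (2S,3R)-3-{[4-(benzyloxy)-3-methoxyphenyl]methyl}-2-hydroxybutanedioic acid; 7 pivalaldehyde
Product: 8 (2R)-3-[4-(benzyloxy)-3-methoxyphenyl]-2-[(2S,4S)-2-tert-butyl-5-oxo-1,3-dioxolan-4-yl]propanoic acid
Conditions: 7 (3 equiv), TsOH·H2O (cat.), H2SO4 (cat.), pentane–CH2Cl2, reflux, water separator; cis isomer purified by crystallisation
Reagents that add atoms: none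
Why: Acid-catalysed acetalization of the α-hydroxy acid should close the five-membered dioxolanone in preference to a six-membered ring with the distal CO2H, and thermodynamic control should favour the cis acetal, whose new stereocentre stores the C3 configuration (self-regeneration of stereocentres).

Step 5
Reactants: 8 (2R)-3-[4-(benzyloxy)-3-methoxyphenyl]-2-[(2S,4S)-2-tert-butyl-5-oxo-1,3-dioxolan-4-yl]propanoic acid
Product: 9 (2S,5S)-5-{(2S)-1-[4-(benzyloxy)-3-methoxyphenyl]-3-hydroxypropan-2-yl}-2-tert-butyl-1,3-dioxolan-4-one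
Conditions: BH3·SMe2 (1.3 equiv), THF, 0 °C; MeOH quench at 0 °C; crude alcohol taken on at once
Reagents that add atoms: none
Why: Borane should reduce the free carboxylic acid (via its acyloxyborane) much faster than the lactone-type dioxolanone carbonyl, under non-basic conditions that leave both stereocentres untouched.

Step 6
Reactants: 9 (2S,5S)-5-{(2S)-1-[4-(benzyloxy)-3-methoxyphenyl]-3-hydroxypropan-2-yl}-2-tert-butyl-1,3-dioxolan-4-one
Product: 10 (2S)-3-[4-(benzyloxy)-3-methoxyphenyl]-2-[(2S,4S)-2-tert-butyl-5-oxo-1,3-dioxolan-4-yl]propyl 4-methylbenzenesulfonate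
Conditions: TsCl (1.3 equiv), pyridine, CH2Cl2, 0 °C
Reagents that add atoms: 4-methylbenzenesulfonyl chloride, Cc1ccc(cc1)S(Cl)(=O)=O
Why: Sulfonylation of the unhindered primary alcohol should be fast at 0 °C, and it caps the hydroxyl before it can attack the dioxolanone carbonyl.

Step 7
Reactants: 10 (2S)-3-[4-(benzyloxy)-3-methoxyphenyl]-2-[(2S,4S)-2-tert-butyl-5-oxo-1,3-dioxolan-4-yl]propyl 4-methylbenzenesulfonate; 11 4-(benzyloxy)-3-methoxybenzaldehyde
Product: 14 (2S,5R,6R,9S)-6-[4-(benzyloxy)-3-methoxyphenyl]-9-{[4-(benzyloxy)-3-methoxyphenyl]methyl}-2-tert-butyl-1,3,7-trioxaspiro[4.4]nonan-4-one, via lithium enolate 12 (not isolated), via lithium aldolate 13 (not isolated)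
Conditions: LiN(iPr)2 (1.05 equiv), THF, −78 °C, 10 min; then 11 (1.2 equiv), −78 °C; then DMPU, −78 to 0 °C
Reagents that add atoms: none
Why: LiN(iPr)2 removes the C3–H of the dioxolanone to give the planar lithium enolate 12, which adds to the aldehyde carbon (C2–C3 bond) to give lithium aldolate 13, whose alkoxide oxygen, the former carbonyl oxygen O1, displaces the primary tosylate at C5 on warming (O1–C5 bond), so that the aldehyde C=O is added across the C3 nucleophile and the C5 electrophile in a formal [3+2] annulation. The closest known reaction type is the tetrahydrofuran annulation of γ-leaving-group carbanions (γ-halo ester, nitrile or sulfone anions) with aldehydes, an aldol addition followed by intramolecular Williamson etherification, run here on a 1,3-dioxolan-4-one enolate, a class whose aldol additions to aldehydes are well known. The only ring closed, the oxolane, forms in the 5-exo-tet mode at an unhindered primary sulfonate carbon. C3 is controlled by the tert-butyl-bearing acetal carbon of the temporary dioxolanone, because the aldehyde should add to the enolate face anti to tert-butyl so that the new C–C bond takes the place of the original hydrogen (net retention); C2 is controlled by a closed, lithium-bridged Zimmerman–Traxler transition state with the aryl group equatorial and the C4 side chain cis to the enolate oxygen, which should place aryl cis to the dioxolanone ring oxygen (2R); C4 is a spectator set in step 2. The step needs aldol addition and O-alkylation by the aldolate to win over self-alkylation of the enolate (3-exo-tet to a cyclopropane, or O-alkylation to a cyclic ketene acetal) and over retro-aldol; this is secured by forming and consuming the enolate at −78 °C, where sulfonate displacement by a lithium enolate is slow, by pairing a hard sulfonate leaving group with the hard alkoxide, and by the quaternary C3 and branched C4, which favour the conformer needed for 5-exo closure (Thorpe–Ingold effect).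

Step 8
Reactants: 14 (2S,5R,6R,9S)-6-[4-(benzyloxy)-3-methoxyphenyl]-9-{[4-(benzyloxy)-3-methoxyphenyl]methyl}-2-tert-butyl-1,3,7-trioxaspiro[4.4]nonan-4-one
Product: 15 (2R,3S,4S)-2-[4-(benzyloxy)-3-methoxyphenyl]-4-{[4-(benzyloxy)-3-methoxyphenyl]methyl}-3-(hydroxymethyl)oxolan-3-ol
Conditions: LiAlH4 (3 equiv), THF, 0 °C; H2O then aq. NaOH work-up
Reagents that add atoms: none
Why: Hydride reduction of the dioxolanone carbonyl should take the acyl carbon to CH2OH and release the C3 tertiary alkoxide with loss of pivalaldehyde (itself reduced), while the oxolane, the benzyl ethers and all three stereocentres are not touched.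

Step 9
Reactants: 15 (2R,3S,4S)-2-[4-(benzyloxy)-3-methoxyphenyl]-4-{[4-(benzyloxy)-3-methoxyphenyl]methyl}-3-(hydroxymethyl)oxolan-3-ol
Product: 16 (2R,3S,4S)-2-(4-hydroxy-3-methoxyphenyl)-4-[(4-hydroxy-3-methoxyphenyl)methyl]-3-(hydroxymethyl)oxolan-3-ol
Conditions: H2 (1 atm), 10% Pd/C, EtOAc–MeOH, rt; stopped after uptake of two equivalents
Reagents that add atoms: none
Why: Catalytic hydrogenolysis should cleave the two aryl benzyl ethers faster than the cyclic benzylic C2–O1 ether under neutral conditions, so the reaction is stopped at that point.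

**Compound list**

1 | 4-(benzyloxy)-3-methoxybenzyl alcohol | COc1cc(CO)ccc1OCc1ccccc1 | starting material
2 | 4-(benzyloxy)-3-methoxybenzyl bromide | COc1cc(CBr)ccc1OCc1ccccc1 | intermediate
3 | dimethyl (S)-malate | COC(=O)C[C@H](O)C(=O)OC | starting material
4 | dilithium alkoxide-enolate of dimethyl (S)-malate | [Li+].[Li+].COC(=O)[C@@H]([O-])C=C([O-])OC | intermediate (not isolated)
5 | dimethyl (2S,3R)-3-{[4-(benzyloxy)-3-methoxyphenyl]methyl}-2-hydroxybutanedioate | COC(=O)[C@@H](O)[C@@H](Cc1ccc(OCc2ccccc2)c(OC)c1)C(=O)OC | intermediate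
6 | (2S,3R)-3-{[4-(benzyloxy)-3-methoxyphenyl]methyl}-2-hydroxybutanedioic acid | OC(=O)[C@@H](O)[C@@H](Cc1ccc(OCc2ccccc2)c(OC)c1)C(=O)O | intermediate
7 | pivalaldehyde (2,2-dimethylpropanal) | CC(C)(C)C=O | starting material
8 | (2R)-3-[4-(benzyloxy)-3-methoxyphenyl]-2-[(2S,4S)-2-tert-butyl-5-oxo-1,3-dioxolan-4-yl]propanoic acid (cis acetal) | CC(C)(C)[C@@H]1OC(=O)[C@@H](O1)[C@@H](Cc2ccc(OCc3ccccc3)c(OC)c2)C(=O)O | intermediate
9 | (2S,5S)-5-{(2S)-1-[4-(benzyloxy)-3-methoxyphenyl]-3-hydroxypropan-2-yl}-2-tert-butyl-1,3-dioxolan-4-one | CC(C)(C)[C@@H]1OC(=O)[C@@H](O1)[C@@H](Cc2ccc(OCc3ccccc3)c(OC)c2)CO | intermediate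
10 | (2S)-3-[4-(benzyloxy)-3-methoxyphenyl]-2-[(2S,4S)-2-tert-butyl-5-oxo-1,3-dioxolan-4-yl]propyl 4-methylbenzenesulfonate | CC(C)(C)[C@@H]1OC(=O)[C@@H](O1)[C@@H](Cc2ccc(OCc3ccccc3)c(OC)c2)COS(=O)(=O)c4ccc(C)cc4 | intermediate
11 | 4-(benzyloxy)-3-methoxybenzaldehyde (O-benzylvanillin) | COc1cc(C=O)ccc1OCc1ccccc1 | starting material
12 | lithium enolate of 10 (2-tert-butyl-1,3-dioxol-4-olate, C3 planar, acetal carbon S) | [Li+].CC(C)(C)[C@@H]1OC([O-])=C(O1)[C@@H](Cc2ccc(OCc3ccccc3)c(OC)c2)COS(=O)(=O)c4ccc(C)cc4 | intermediate (not isolated)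
13 | lithium aldolate: lithium alkoxide of (2S)-2-[(2S,4R)-4-{(R)-[4-(benzyloxy)-3-methoxyphenyl](hydroxy)methyl}-2-tert-butyl-5-oxo-1,3-dioxolan-4-yl]-3-[4-(benzyloxy)-3-methoxyphenyl]propyl 4-methylbenzenesulfonate | [Li+].CC(C)(C)[C@@H]1OC(=O)[C@](O1)([C@H]([O-])c2ccc(OCc3ccccc3)c(OC)c2)[C@@H](Cc4ccc(OCc5ccccc5)c(OC)c4)COS(=O)(=O)c6ccc(C)cc6 | intermediate (not isolated)
14 | (2S,5R,6R,9S)-6-[4-(benzyloxy)-3-methoxyphenyl]-9-{[4-(benzyloxy)-3-methoxyphenyl]methyl}-2-tert-butyl-1,3,7-trioxaspiro[4.4]nonan-4-one | CC(C)(C)[C@@H]1OC(=O)[C@@]2(O1)[C@@H](Cc3ccc(OCc4ccccc4)c(OC)c3)CO[C@@H]2c5ccc(OCc6ccccc6)c(OC)c5 | intermediate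
15 | (2R,3S,4S)-2-[4-(benzyloxy)-3-methoxyphenyl]-4-{[4-(benzyloxy)-3-methoxyphenyl]methyl}-3-(hydroxymethyl)oxolan-3-ol | COc1cc(C[C@H]2CO[C@H](c3ccc(OCc4ccccc4)c(OC)c3)[C@@]2(O)CO)ccc1OCc5ccccc5 | intermediate
16 | (2R,3S,4S)-2-(4-hydroxy-3-methoxyphenyl)-4-[(4-hydroxy-3-methoxyphenyl)methyl]-3-(hydroxymethyl)oxolan-3-ol | COc1cc(C[C@H]2CO[C@H](c3ccc(O)c(OC)c3)[C@@]2(O)CO)ccc1O | target

**Step count and risks**

Total steps: 9. Longest linear sequence: 9 (1 → 2 → 5 → 6 → 8 → 9 → 10 → 14 → 15 → 16).

Steps most likely to fail: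

1. Step 7. On the warming needed for ring closure, the hindered lithium aldolate may revert by retro-aldol, after which the free enolate alkylates itself on carbon or oxygen instead of the alkoxide closing the oxolane; facial selectivity at the aldehyde carbon may also be incomplete. The fallback sets out from 10 and comes back at 14. The enolate (LiN(iPr)2, THF, −78 °C) and aldehyde 11 are combined as before, but the mixture is quenched at −78 °C with AcOH, so that the neutral hydroxy tosylate F1 is isolated and C2 epimers can be separated. F1 is then heated with 2,6-lutidine in MeCN at 60 °C, where the un-ionized benzylic hydroxyl displaces the primary tosylate (5-exo-tet, the usual behaviour of 1,4-diol monotosylates). No alkoxide is present, so the retro-aldol channel is closed, and 14 results.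

2. Step 5. Acyl transfer from the dioxolanone to the new primary hydroxyl (lactonization with loss of pivalaldehyde) may outrun isolation and tosylation. The fallback sets out from 8 and comes back at 15; it keeps C5 at the ester level so that no free hydroxyl ever faces the dioxolanone. Acid 8 is esterified (Me3SiCHN2, MeOH–toluene) to the methyl ester F2. Its dioxolanone enolate (LiN(iPr)2, THF, −78 °C; the ring α-C–H is the more acidic one) adds to aldehyde 11, and the aldolate closes on the methyl ester (5-exo-trig lactonization) to the spiro bis-lactone F3, which has the same C2–C3 and O1–C5 connectivity. Both carbonyls are reduced with iBu2AlH (CH2Cl2, −78 °C) to the bis-lactol F4. Ionic reduction (Et3SiH, BF3·OEt2, CH2Cl2, −78 °C) gives the spiro oxolane–dioxolane F5. Its pivalaldehyde acetal is hydrolysed (aq. AcOH, 50 °C) to diol 15.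

3. Step 4. Thermodynamic acetalization of the branched hydroxy diacid may be slow and incompletely cis-selective, and the isomers may be hard to separate. The fallback sets out from 6 and comes back at 8 and uses kinetic, silyl-mediated acetalization. Diacid 6 is persilylated (Me3SiCl, Et3N, CH2Cl2) to the tris(trimethylsilyl) derivative F6. F6 is treated with pivalaldehyde 7 and Me3SiOTf (cat.) in CH2Cl2 at −78 °C, conditions known to favour cis-dioxolanones. Aqueous work-up cleaves the remaining silyl ester and gives 8.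

**Further compounds**

F1 | step 7 | (2S)-2-[(2S,4R)-4-{(R)-[4-(benzyloxy)-3-methoxyphenyl](hydroxy)methyl}-2-tert-butyl-5-oxo-1,3-dioxolan-4-yl]-3-[4-(benzyloxy)-3-methoxyphenyl]propyl 4-methylbenzenesulfonate | CC(C)(C)[C@@H]1OC(=O)[C@](O1)([C@H](O)c2ccc(OCc3ccccc3)c(OC)c2)[C@@H](Cc4ccc(OCc5ccccc5)c(OC)c4)COS(=O)(=O)c6ccc(C)cc6
F2 | step 5 | methyl (2R)-3-[4-(benzyloxy)-3-methoxyphenyl]-2-[(2S,4S)-2-tert-butyl-5-oxo-1,3-dioxolan-4-yl]propanoate | CC(C)(C)[C@@H]1OC(=O)[C@@H](O1)[C@@H](Cc2ccc(OCc3ccccc3)c(OC)c2)C(=O)OC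
F3 | step 5 | (2S,5R,6R,9R)-6-[4-(benzyloxy)-3-methoxyphenyl]-9-{[4-(benzyloxy)-3-methoxyphenyl]methyl}-2-tert-butyl-1,3,7-trioxaspiro[4.4]nonane-4,8-dione | CC(C)(C)[C@@H]1OC(=O)[C@@]2(O1)[C@@H](Cc3ccc(OCc4ccccc4)c(OC)c3)C(=O)O[C@@H]2c5ccc(OCc6ccccc6)c(OC)c5
F4 | step 5 | bis-lactol of F3: 6-[4-(benzyloxy)-3-methoxyphenyl]-9-{[4-(benzyloxy)-3-methoxyphenyl]methyl}-2-tert-butyl-1,3,7-trioxaspiro[4.4]nonane-4,8-diol, other centres as in F3, epimer mixture at C4 and C8 | CC(C)(C)[C@@H]1OC(O)[C@@]2(O1)[C@@H](Cc3ccc(OCc4ccccc4)c(OC)c3)C(O)O[C@@H]2c5ccc(OCc6ccccc6)c(OC)c5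
F5 | step 5 | (2R,5S,6R,9S)-6-[4-(benzyloxy)-3-methoxyphenyl]-9-{[4-(benzyloxy)-3-methoxyphenyl]methyl}-2-tert-butyl-1,3,7-trioxaspiro[4.4]nonane | CC(C)(C)[C@@H]1OC[C@@]2(O1)[C@@H](Cc3ccc(OCc4ccccc4)c(OC)c3)CO[C@@H]2c5ccc(OCc6ccccc6)c(OC)c5
F6 | step 4 | bis(trimethylsilyl) (2S,3R)-3-{[4-(benzyloxy)-3-methoxyphenyl]methyl}-2-[(trimethylsilyl)oxy]butanedioate | C[Si](C)(C)OC(=O)[C@@H](O[Si](C)(C)C)[C@@H](Cc1ccc(OCc2ccccc2)c(OC)c1)C(=O)O[Si](C)(C)C
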